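**Plan**

Labels: C7 = CH(4-hydroxyphenyl) inside the seven-membered ring; C8 = CH shared by the seven- and five-membered rings; C10 and C9 = the other two indane CH (4-hydroxyphenyl and 3,5-dihydroxyphenyl); ring A = resorcinol bonded to C7 (a6) and C=O (a1); ring B = resorcinol bonded to C8 (b1), C=O (b2) and C9 (b6).
Retrosynthetic cuts, in order: six O–methyl and two aryl C–O bonds (both 4-hydroxyphenyl groups travel as 4-chlorophenyl), C(=O)–b2, C7–a6, then b1–C8 (undone as a 1,2-shift of b1 back to C7, indane → 1,2-dihydronaphthalene), then C7–aryl, C7–C8 together with C9–C10, and C9–b6.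
Enabling feature: C8 holds b1 of ring B next to the exocyclic benzylic carbon C7. This is the pattern left when the six-membered ring b1–C7=C8–C10–C9–b6 contracts by moving b1 from C7 to C8. That ring is easy to make, because b1 (meta to both ring-B oxygens) brings C7 along as an ester carbon and C9 reacts as a benzylic carbanion.
Forward order: ring-B benzoate plus benzyl unit (C9–b6), six-membered ring by Michael–Dieckmann annulation, C7 aryl and C7=C8, five-membered ring by iodine(III) ring contraction, ring A on C7 as a phthalide, seven-membered ring by Friedel–Crafts acylation at b2, Cl → OH, demethylation.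
Stereochemistry: C9/C10 trans by base equilibration of C9 in the tetralone; absolute configuration by CBS kinetic resolution of that tetralone; C8 by iodine attack anti to the C10 aryl followed by inversion (also the favoured α-keto epimer); C7 by allylic-strain-controlled hydride transfer to the C7 cation.

Key step: step 7

Remark: 8 and 9 are racemates and are written as both enantiomers joined by a dot; from 10 on every compound is a single enantiomer.

**Route**

Step 1
Reactants: 1 methyl 3,5-dimethoxybenzoate
Product: 2 methyl 2-iodo-3,5-dimethoxybenzoate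
Conditions: NIS, TFA (cat.), MeCN, rt
Reagents that add atoms: N-iodosuccinimide, O=C1CCC(=O)N1I
Why: Electrophilic aromatic iodination of the 3,5-dimethoxybenzoate should occur at C2, para to one methoxy group and ortho to the other, as its halogenations generally do, since C4 lies between two methoxy groups.

Step 2
Reactants: 2 methyl 2-iodo-3,5-dimethoxybenzoate; 3 3,5-dimethoxybenzyl chloride
Product: 5 methyl 2-(3,5-dimethoxybenzyl)-3,5-dimethoxybenzoate, via benzylzinc chloride 4 (not isolated)
Conditions: 3, Zn dust, LiCl, THF, rt; then 2, Pd(OAc)2 (cat.), SPhos (cat.), THF, 40 °C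
Reagents that add atoms: none
Why: Zinc insertion into the benzylic chloride followed by Negishi cross-coupling forms the C9–b6 bond at a doubly ortho-substituted aryl iodide without touching the ester, a coupling for which bulky biarylphosphine ligands are well established.

Step 3
Reactants: 5 methyl 2-(3,5-dimethoxybenzyl)-3,5-dimethoxybenzoate; 6 methyl (E)-3-(4-chlorophenyl)acrylate
Product: 8 (±)-methyl 3,4-trans-3-(4-chlorophenyl)-4-(3,5-dimethoxyphenyl)-1-hydroxy-5,7-dimethoxy-3,4-dihydronaphthalene-2-carboxylate (enol form of the β-keto ester), via lithiated benzoate 7 (not isolated)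
Conditions: LDA, THF, −78 °C; then 6, −78 °C → rt; 1 M HCl
Reagents that add atoms: none
Why: Lateral lithiation of the 2-benzylbenzoate followed by Michael addition to the cinnamate and Dieckmann closure onto the ring-B ester (Staunton–Weinreb annulation) should form C9–C10 and C8–C7 in one operation and create C9 and C10 in racemic form, their relative configuration being settled in step 4.

Step 4
Reactants: 8 (±)-β-keto ester
Product: 9 (±)-trans-3-(4-chlorophenyl)-4-(3,5-dimethoxyphenyl)-5,7-dimethoxy-3,4-dihydronaphthalen-1(2H)-one, (3S,4S)/(3R,4R)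
Conditions: LiCl, DMSO/H2O, 150 °C; then KOt-Bu (cat.), t-BuOH/THF, rt, argon
Reagents that add atoms: none
Why: Krapcho dealkoxycarbonylation removes the ester carbon, and because C9–H is doubly benzylic and ortho-vinylogous to the ketone, catalytic alkoxide should equilibrate C9 through the extended enolate to the trans isomer, in which the two aryl groups are anti and the C9 aryl avoids the peri methoxy group.

Step 5
Reactants: 9 (±)-trans-tetralone
Product: 10 (3S,4S)-3-(4-chlorophenyl)-4-(3,5-dimethoxyphenyl)-5,7-dimethoxy-3,4-dihydronaphthalen-1(2H)-one (recovered ketone)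
Conditions: (R)-Me-CBS (20 mol %), BH3·SMe2 (0.6 equiv), THF, −20 °C, MeOH quench just past half conversion; chromatography
Reagents that add atoms: none
Why: Kinetic resolution by Corey–Bakshi–Shibata reduction: the (R)-catalyst gives (1S)-alcohols, which for the (3R,4R)-ketone means hydride attack on the face away from the pseudo-axial C3 aryl (matched, fast) and for the (3S,4S)-ketone attack past that aryl (mismatched, slow), so the (3S,4S)-ketone should remain and fix the absolute configuration of C9 and C10.

Step 6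
Reactants: 10 (3S,4S)-tetralone; 11 4-chlorophenylmagnesium bromide
Product: 13 (1S,2S)-2,4-bis(4-chlorophenyl)-1-(3,5-dimethoxyphenyl)-6,8-dimethoxy-1,2-dihydronaphthalene (C1 and C2 aryl groups trans), via tertiary carbinol 12 (not isolated)
Conditions: 11, LaCl3·2LiCl, THF, 0 °C; then p-TsOH·H2O (cat.), toluene, 40 °C
Reagents that add atoms: none
Why: Lanthanum-assisted Grignard 1,2-addition suppresses enolisation of the tetralone, and acid-catalysed E1 dehydration of the doubly benzylic carbinol can only give the C7=C8 alkene, C9 and C10 being untouched.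

Step 7
Reactants: 13 (1S,2S)-2,4-bis(4-chlorophenyl)-1-(3,5-dimethoxyphenyl)-6,8-dimethoxy-1,2-dihydronaphthalene
Product: 15 (4-chlorophenyl)[(1S,2R,3S)-2-(4-chlorophenyl)-3-(3,5-dimethoxyphenyl)-4,6-dimethoxy-2,3-dihydro-1H-inden-1-yl]methanone (1,2-trans, 2,3-trans), via methoxy iodane adduct 14 (not isolated)
Conditions: PhI(OH)OTs (1.1 equiv), MeOH/CH2Cl2 3:1 containing 5% H2O, 0 °C → rt; then 1 M HCl, THF
Reagents that add atoms: water, O
Why: PhI(OH)OTs places its electrophilic iodine on C8 from the alkene face anti to the C10 aryl and methanol adds anti at C7 to give 14, whose ring-flipped conformer has the C8–I bond equatorial and antiperiplanar to the C7–b1 bond. Ring B then shifts from C7 to C8 through a phenonium-like transition state as iodobenzene leaves, and the C7 oxocarbenium ion so formed is hydrolysed to the aryl ketone. The closest known reactions are the iodine(III)-mediated oxidative ring contraction of 1,2-dihydronaphthalenes to 1-acylindanes and the hydroxy(tosyloxy)iodobenzene-induced 1,2-aryl shift of 1,1-diarylalkenes to α-aryl ketones. The five-membered ring closes by a Wagner–Meerwein-type 1,2-aryl shift (6 → 5 contraction), not by a new cyclisation. C8 is formed with inversion at the carbon that carried iodine, so iodine attack anti to the C10 aryl gives the 1,2-trans relation, and because C8 is α to the new ketone the trans,trans indane is also the isomer reached by enolisation. The step needs migration of ring B instead of either pendant aryl group and oxidation of the alkene instead of the arenes: chlorine makes the C7 aryl a poor migrating group and a poor cation stabiliser, so 14 keeps its anti configuration and only the ring bond can align with C8–I, chlorine on the C10 aryl shuts off its neighbouring-group participation, and methanol at 0 °C keeps iodonium formation on the dimethoxyarenes slow.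

Step 8
Reactants: 15 indan-1-yl 4-chlorophenyl ketone; 2 methyl 2-iodo-3,5-dimethoxybenzoate
Product: 17 3-(4-chlorophenyl)-3-[(1S,2R,3S)-2-(4-chlorophenyl)-3-(3,5-dimethoxyphenyl)-4,6-dimethoxy-2,3-dihydro-1H-inden-1-yl]-4,6-dimethoxy-2-benzofuran-1(3H)-one (either C3 epimer serves), via arylmagnesium chloride 16 (not isolated)
Conditions: 2, i-PrMgCl·LiCl, THF, −40 °C; then LaCl3·2LiCl, 15, −40 °C → rt
Reagents that add atoms: none
Why: Iodine–magnesium exchange gives an ester-bearing aryl Grignard reagent of low basicity whose lanthanum-assisted 1,2-addition to the electron-poor aryl ketone is followed by lactonisation of the alkoxide onto the neighbouring ester (phthalide synthesis), and the configuration of the new C7 centre is irrelevant because step 9 planarises it.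

Step 9
Reactants: 17 phthalide
Product: 18 2-{(S)-(4-chlorophenyl)[(1R,2S,3S)-2-(4-chlorophenyl)-3-(3,5-dimethoxyphenyl)-4,6-dimethoxy-2,3-dihydro-1H-inden-1-yl]methyl}-3,5-dimethoxybenzoic acid
Conditions: Et3SiH (excess), TFA/CH2Cl2, −20 → 0 °C
Reagents that add atoms: none
Why: Ionic hydrogenation: acid opens the phthalide to the C7 cation stabilised by the ortho and para methoxy groups of ring A, and irreversible hydride transfer should occur in the conformer with C8–H eclipsing ring A (1,3-allylic strain) from the ring-B side, the C10 side being covered by the cis C9 aryl group, which places H7 anti to H8 as in the target.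

Step 10
Reactants: 18 acid
Product: 20 (7S,8R,9S,10S)-hexa-O-methyl ether of the target carrying 4-chlorophenyl in place of both 4-hydroxyphenyl groups (dibenzocycloheptenone fused to the indane), via mixed anhydride 19 (not isolated)
Conditions: TFAA, BF3·OEt2 (cat.), CH2Cl2, 0 °C → rt
Reagents that add atoms: none
Why: Intramolecular Friedel–Crafts acylation through the mixed anhydride closes the seven-membered ring at b2, the only reachable position ortho and para to methoxy groups, while the competing six-membered (anthrone-type) closure onto the C7 aryl ring is switched off by its chlorine substituent.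

Step 11
Reactants: 20 dichloro ketone
Product: 21 (7S,8R,9S,10S)-hexa-O-methyl ether of the target with both 4-hydroxyphenyl groups free
Conditions: Pd2(dba)3 (cat.), t-BuXPhos (cat.), KOH, 1,4-dioxane/H2O, 100 °C; then 1 M HCl
Reagents that add atoms: potassium hydroxide, [K+].[OH-]
Why: Palladium-catalysed hydroxylation of aryl chlorides with hydroxide and a bulky biarylphosphine converts both C–Cl bonds into phenols and leaves the methyl ethers, the non-enolisable diaryl ketone and the four stereocentres alone.

Step 12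
Reactants: 21 bisphenol hexamethyl ether
Product: 22 CNP0116600.1, (7S,8R,9S,10S)
Conditions: BBr3 (excess), CH2Cl2, −78 °C → rt; then H2O
Reagents that add atoms: none
Why: Boron tribromide cleaves all six aryl methyl ethers by the usual Lewis acid–bromide dealkylation, a deprotection that is standard for permethylated resveratrol oligomers and does not affect the benzylic stereocentres.

**Compound list**

1 | methyl 3,5-dimethoxybenzoate | COC(=O)c1cc(OC)cc(OC)c1 | starting material
2 | methyl 2-iodo-3,5-dimethoxybenzoate | COC(=O)c1cc(OC)cc(OC)c1I | intermediate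
3 | 3,5-dimethoxybenzyl chloride | COc1cc(CCl)cc(OC)c1 | starting material
4 | (3,5-dimethoxybenzyl)zinc chloride | COc1cc(C[Zn]Cl)cc(OC)c1 | intermediate
5 | methyl 2-(3,5-dimethoxybenzyl)-3,5-dimethoxybenzoate | COC(=O)c1cc(OC)cc(OC)c1Cc1cc(OC)cc(OC)c1 | intermediate
6 | methyl (E)-3-(4-chlorophenyl)acrylate | COC(=O)/C=C/c1ccc(Cl)cc1 | starting material
7 | methyl 2-[(3,5-dimethoxyphenyl)(lithio)methyl]-3,5-dimethoxybenzoate | COC(=O)c1cc(OC)cc(OC)c1C([Li])c1cc(OC)cc(OC)c1 | intermediate
8 | (±)-methyl 3,4-trans-3-(4-chlorophenyl)-4-(3,5-dimethoxyphenyl)-1-hydroxy-5,7-dimethoxy-3,4-dihydronaphthalene-2-carboxylate | COC(=O)C1=C(O)c2cc(OC)cc(OC)c2[C@H](c2cc(OC)cc(OC)c2)[C@H]1c1ccc(Cl)cc1.COC(=O)C1=C(O)c2cc(OC)cc(OC)c2[C@@H](c2cc(OC)cc(OC)c2)[C@@H]1c1ccc(Cl)cc1 | intermediate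
9 | (±)-trans-3-(4-chlorophenyl)-4-(3,5-dimethoxyphenyl)-5,7-dimethoxy-3,4-dihydronaphthalen-1(2H)-one | O=C1C[C@H](c2ccc(Cl)cc2)[C@@H](c2cc(OC)cc(OC)c2)c2c(OC)cc(OC)cc12.O=C1C[C@@H](c2ccc(Cl)cc2)[C@H](c2cc(OC)cc(OC)c2)c2c(OC)cc(OC)cc12 | intermediate
10 | (3S,4S)-3-(4-chlorophenyl)-4-(3,5-dimethoxyphenyl)-5,7-dimethoxy-3,4-dihydronaphthalen-1(2H)-one | O=C1C[C@H](c2ccc(Cl)cc2)[C@@H](c2cc(OC)cc(OC)c2)c2c(OC)cc(OC)cc12 | intermediate
11 | 4-chlorophenylmagnesium bromide | Clc1ccc([Mg]Br)cc1 | starting material
12 | (3S,4S)-1,3-bis(4-chlorophenyl)-4-(3,5-dimethoxyphenyl)-5,7-dimethoxy-1,2,3,4-tetrahydronaphthalen-1-ol (drawn with the new aryl anti to the C3 aryl; C1 is of no consequence) | O[C@]1(c2ccc(Cl)cc2)C[C@H](c2ccc(Cl)cc2)[C@@H](c2cc(OC)cc(OC)c2)c2c(OC)cc(OC)cc12 | intermediate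
13 | (1S,2S)-2,4-bis(4-chlorophenyl)-1-(3,5-dimethoxyphenyl)-6,8-dimethoxy-1,2-dihydronaphthalene | Clc1ccc(cc1)C1=C[C@H](c2ccc(Cl)cc2)[C@@H](c2cc(OC)cc(OC)c2)c2c(OC)cc(OC)cc12 | intermediate
14 | anti adduct of 13: C7–OMe, C8–I(Ph)OTs, iodine trans to the C10 aryl | CO[C@]1(c2ccc(Cl)cc2)[C@@H](I(OS(=O)(=O)c2ccc(C)cc2)c2ccccc2)[C@H](c2ccc(Cl)cc2)[C@@H](c2cc(OC)cc(OC)c2)c2c(OC)cc(OC)cc12 | intermediate
15 | (4-chlorophenyl)[(1S,2R,3S)-2-(4-chlorophenyl)-3-(3,5-dimethoxyphenyl)-4,6-dimethoxy-2,3-dihydro-1H-inden-1-yl]methanone | O=C(c1ccc(Cl)cc1)[C@@H]1c2cc(OC)cc(OC)c2[C@H](c2cc(OC)cc(OC)c2)[C@H]1c1ccc(Cl)cc1 | intermediate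
16 | methyl 2-(chloromagnesio)-3,5-dimethoxybenzoate | COC(=O)c1cc(OC)cc(OC)c1[Mg]Cl | intermediate
17 | 3-(4-chlorophenyl)-3-[(1S,2R,3S)-2-(4-chlorophenyl)-3-(3,5-dimethoxyphenyl)-4,6-dimethoxy-2,3-dihydro-1H-inden-1-yl]-4,6-dimethoxy-2-benzofuran-1(3H)-one (C3 epimers) | O=C1OC(c2ccc(Cl)cc2)([C@@H]2c3cc(OC)cc(OC)c3[C@H](c3cc(OC)cc(OC)c3)[C@H]2c2ccc(Cl)cc2)c2c1cc(OC)cc2OC | intermediate
18 | 2-{(S)-(4-chlorophenyl)[(1R,2S,3S)-2-(4-chlorophenyl)-3-(3,5-dimethoxyphenyl)-4,6-dimethoxy-2,3-dihydro-1H-inden-1-yl]methyl}-3,5-dimethoxybenzoic acid | OC(=O)c1cc(OC)cc(OC)c1[C@H](c1ccc(Cl)cc1)[C@@H]1c2cc(OC)cc(OC)c2[C@H](c2cc(OC)cc(OC)c2)[C@H]1c1ccc(Cl)cc1 | intermediate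
19 | mixed trifluoroacetic anhydride of 18 | O=C(OC(=O)C(F)(F)F)c1cc(OC)cc(OC)c1[C@H](c1ccc(Cl)cc1)[C@@H]1c2cc(OC)cc(OC)c2[C@H](c2cc(OC)cc(OC)c2)[C@H]1c1ccc(Cl)cc1 | intermediate
20 | (7S,8R,9S,10S)-bis(4-chlorophenyl) hexamethyl ether analogue of the target | O=C1c2cc(OC)cc(OC)c2[C@H](c2ccc(Cl)cc2)[C@@H]2c3c1c(OC)cc(OC)c3[C@H](c1cc(OC)cc(OC)c1)[C@H]2c1ccc(Cl)cc1 | intermediate
21 | (7S,8R,9S,10S)-hexa-O-methyl ether of the target (both 4-hydroxyphenyl groups free) | O=C1c2cc(OC)cc(OC)c2[C@H](c2ccc(O)cc2)[C@@H]2c3c1c(OC)cc(OC)c3[C@H](c1cc(OC)cc(OC)c1)[C@H]2c1ccc(O)cc1 | intermediate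
22 | CNP0116600.1 | O=C1c2cc(O)cc(O)c2[C@H](c2ccc(O)cc2)[C@@H]2c3c1c(O)cc(O)c3[C@H](c1cc(O)cc(O)c1)[C@H]2c1ccc(O)cc1 | target

**Step count and risks**

Total steps: 12. Longest linear sequence: 12 steps (1 → 22). Compound 2 is drawn on twice, in steps 2 and 8.

Steps most likely to fail:

Step 7.
- What may go wrong: methoxy participation from the diaxial conformer of the adduct could lead to simple 1,2-addition. Residual migration of the 4-chlorophenyl group is possible after loss of configuration at C7. Oxidative dehydrogenation to the naphthalene, or attack of iodine(III) on the dimethoxyarenes, could also compete with the shift of ring B.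
- Fallback: setting out from 13, iodomethoxylation (NIS, MeOH/CH2Cl2, −20 °C) should give, by the same anti addition, 2,4-bis(4-chlorophenyl)-1-(3,5-dimethoxyphenyl)-3-iodo-4,6,8-trimethoxy-1,2,3,4-tetrahydronaphthalene F1. Silver(I)-assisted ionisation of its C8–I bond (AgBF4, CH2Cl2/MeOH, 0 °C) then triggers the same shift of b1. Aqueous acid hydrolysis of the resulting oxocarbenium ion or ketal returns to the route at 15. Alkene activation and departure of the leaving group are thereby separated, and no iodine(III) oxidant meets the arenes.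

Step 8.
- What may go wrong: deprotonation of 15 at the acidic C8–H, steric blocking of 1,2-addition by the two ortho substituents of the nucleophile, and self-condensation of the ester-bearing Grignard reagent on warming.
- Fallback: setting out from 15, the easy enolisation is put to use. KHMDS and PhNTf2 (THF, −78 °C) should give (4-chlorophenyl)(indan-1-ylidene)methyl triflate F2 (E/Z). Miyaura borylation of 2 (B2pin2, KOAc, Pd(dppf)Cl2) gives methyl 3,5-dimethoxy-2-(4,4,5,5-tetramethyl-1,3,2-dioxaborolan-2-yl)benzoate F3. Suzuki coupling (Pd/SPhos, K3PO4, toluene/H2O) joins them to methyl 2-[(4-chlorophenyl)(indan-1-ylidene)methyl]-3,5-dimethoxybenzoate F4. In TFA/CH2Cl2, protonation of F4 at C8 (the trans,trans indane being the less strained arrangement) produces the C7 cation. The ester carbonyl captures this cation with loss of its methyl group, and the sequence comes back at 17.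

Step 9.
- What may go wrong: poor facial selectivity of hydride transfer at C7, proton loss from the cation to the tetrasubstituted alkene with reprotonation that erodes C8, and reversible trapping of the cation by the cis C9 aryl ring.
- Fallback: setting out from 17, the C7 epimers are carried on instead of being controlled at this stage. The 7-epimeric acid F5 is cyclised as in step 10 to the 7-epimeric dichloro ketone F6. Its C7–H lies ortho to the diaryl ketone, so KHMDS (THF, 0 °C) should give the extended enolate. Protonation (AcOH, −78 °C) has to occur perpendicular to ring A, which in the boat locked by the indane places H7 anti to H8. The sequence comes back at 20.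

**Further compounds**

F1 | step 7 | 2,4-bis(4-chlorophenyl)-1-(3,5-dimethoxyphenyl)-3-iodo-4,6,8-trimethoxy-1,2,3,4-tetrahydronaphthalene (I trans to OMe and to the C2 aryl) | CO[C@]1(c2ccc(Cl)cc2)[C@@H](I)[C@H](c2ccc(Cl)cc2)[C@@H](c2cc(OC)cc(OC)c2)c2c(OC)cc(OC)cc12
F2 | step 8 | (4-chlorophenyl)[2-(4-chlorophenyl)-3-(3,5-dimethoxyphenyl)-4,6-dimethoxy-2,3-dihydro-1H-inden-1-ylidene]methyl trifluoromethanesulfonate (E/Z) | FC(F)(F)S(=O)(=O)OC(c1ccc(Cl)cc1)=C1c2cc(OC)cc(OC)c2[C@H](c2cc(OC)cc(OC)c2)[C@H]1c1ccc(Cl)cc1
F3 | step 8 | methyl 3,5-dimethoxy-2-(4,4,5,5-tetramethyl-1,3,2-dioxaborolan-2-yl)benzoate | COC(=O)c1cc(OC)cc(OC)c1B1OC(C)(C)C(C)(C)O1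
F4 | step 8 | methyl 2-{(4-chlorophenyl)[2-(4-chlorophenyl)-3-(3,5-dimethoxyphenyl)-4,6-dimethoxy-2,3-dihydro-1H-inden-1-ylidene]methyl}-3,5-dimethoxybenzoate (E/Z) | COC(=O)c1cc(OC)cc(OC)c1C(c1ccc(Cl)cc1)=C1c2cc(OC)cc(OC)c2[C@H](c2cc(OC)cc(OC)c2)[C@H]1c1ccc(Cl)cc1
F5 | step 9 | C7 epimer of acid 18 | OC(=O)c1cc(OC)cc(OC)c1[C@@H](c1ccc(Cl)cc1)[C@@H]1c2cc(OC)cc(OC)c2[C@H](c2cc(OC)cc(OC)c2)[C@H]1c1ccc(Cl)cc1
F6 | step 9 | C7 epimer of dichloro ketone 20 | O=C1c2cc(OC)cc(OC)c2[C@@H](c2ccc(Cl)cc2)[C@@H]2c3c1c(OC)cc(OC)c3[C@H](c1cc(OC)cc(OC)c1)[C@H]2c1ccc(Cl)cc1
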